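Cuts: first O1–C2 of ring C (cyclodehydration in reverse), then C2–C3 and C2–C1' together. This leaves a ring A methyl ketone, carbon monoxide and a ring B aryl bromide.
Enabling feature: C2 is bonded only to O1, C3 and C1' of ring B and stands at the carboxylic acid oxidation level. It can therefore enter as CO between an enolate carbon (C3) and an aryl halide carbon (C1').
Forward: rings A and B are bought as arenes and dressed separately, with all four phenols as benzyl ethers. CO then links them to the open C4–C3–C2 diketone chain without ring closure.
Hydrogenolysis frees the phenols, and ring C closes last by acid-catalysed attack of a ring A ortho hydroxyl on C2 with loss of water.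
The ring B pattern comes from symmetric 1,2,3,4-tetramethoxybenzene: one inner methyl group is removed and bromine enters para to the new hydroxyl.
Stereochemistry: the target has no stereocentre and no configured double bond, so none has to be set.

Key step: step 5

Remark on the chemistry: the 1,3-diketones are drawn as diketo tautomers although they should be largely enolised. The debenzylated one may sit partly as its ring-closed 2-hydroxyflavanone hemiketal. All these forms converge on the flavone under acid.

Step 1
Reactants: 1 1-(2,4,6-trihydroxyphenyl)ethanone (2',4',6'-trihydroxyacetophenone), 2 benzyl bromide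
Product: 3 1-[2,4,6-tris(benzyloxy)phenyl]ethanone
Conditions: BnBr (3.6 equiv), K2CO3 (5 equiv), DMF, 80 °C
Reagents that add atoms: benzyl bromide, BrCc1ccccc1
Why: Williamson etherification with K2CO3 in a dipolar aprotic solvent favours O- over C-alkylation of the phloroglucinol nucleus, and excess halide with heat also caps the two carbonyl-chelated ortho hydroxyls, so that ring A enters step 5 without any acidic OH.

Step 2
Reactants: 4 1,2,3,4-tetramethoxybenzene
Product: 6 2,3,6-trimethoxyphenol, via aryloxydichloroborane 5 (not isolated)
Conditions: BCl3 (1.05 equiv), CH2Cl2, −78 °C to 0 °C; then H2O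
Reagents that add atoms: boron trichloride, ClB(Cl)Cl (boron and chlorine stay only in 5; none of its atoms is left in 6)
Why: Lewis acid ether cleavage with BCl3 is known to pick a methoxy group flanked on both sides, since that group is twisted out of the ring plane and has the most basic oxygen; the two inner methoxy groups of 4 are equivalent by symmetry, chloride removes the methyl group by SN2, and one equivalent at low temperature should stop at 5, which water hydrolyses to 6.

Step 3
Reactants: 6 2,3,6-trimethoxyphenol
Product: 7 4-bromo-2,3,6-trimethoxyphenol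
Conditions: NBS (1.0 equiv), MeCN, −20 °C to 0 °C, dark
Reagents that add atoms: N-bromosuccinimide, O=C1CCC(=O)N1Br
Why: Electrophilic aromatic bromination should go to C4, para to the free hydroxyl (the strongest donor) and ortho to the 3-methoxy group, whereas C5 is served para only by the 2-methoxy group, which its two neighbours twist out of conjugation.

Step 4
Reactants: 7 4-bromo-2,3,6-trimethoxyphenol, 2 benzyl bromide
Product: 8 2-(benzyloxy)-5-bromo-1,3,4-trimethoxybenzene (ring order: OMe, OBn, OMe, OMe, Br, H)
Conditions: BnBr (1.2 equiv), K2CO3 (2 equiv), DMF, 60 °C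
Reagents that add atoms: benzyl bromide, BrCc1ccccc1
Why: Williamson etherification masks the future 4'-OH with the same group that protects ring A, so that all four come off together, and the aryl bromide is inert to K2CO3.

Step 5
Reactants: 3 1-[2,4,6-tris(benzyloxy)phenyl]ethanone, 8 2-(benzyloxy)-5-bromo-1,3,4-trimethoxybenzene, 9 carbon monoxide
Product: 12 1-[4-(benzyloxy)-2,3,5-trimethoxyphenyl]-3-[2,4,6-tris(benzyloxy)phenyl]propane-1,3-dione, via sodium enolate 10 (not isolated), via sodium diketonate 11 (not isolated)
Conditions: 3 (2 equiv), NaN(SiMe3)2 (2.1 equiv), THF, 0 °C to rt; then 8 (1 equiv), Pd(dba)2 (5 mol %), 1,3-bis(diphenylphosphino)propane (dppp, 6 mol %), CO (1–2 bar, closed vessel), THF, 80 °C; then 1 M HCl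
Reagents that add atoms: carbon monoxide, [C-]#[O+]; NaN(SiMe3)2, C[Si](C)(C)[N-][Si](C)(C)C.[Na+] (sodium, only in 10 and 11)
Why: Zerovalent palladium carrying dppp adds oxidatively into the C–Br bond of 8, CO inserts into the aryl–palladium bond to give an aroyl complex of divalent palladium, and the carbon terminus of enolate 10 replaces bromide and leaves with the aroyl group by reductive elimination, so that C1'–C2 and C2–C3 form in one operation. The closest known reaction is exactly this type, the palladium-catalysed carbonylative alpha-arylation of aryl methyl ketones with aryl bromides (electron-rich ones included) under a hexamethyldisilazide base to give 1,3-diketones. No ring closes and no stereocentre is formed. The first selectivity needed is carbonylative against direct alpha-arylation, and it is secured because CO insertion at a chelated arylpalladium is faster than enolate transfer even at low CO pressure, which also leaves enough unsaturated zerovalent palladium for the slow addition to this electron-rich, ortho-methoxylated bromide. The second is carbon against oxygen acylation and single against double acylation: an enol ester formed at oxygen is itself an acyl donor toward 10, and the second equivalent of enolate turns 12 at once into the chelated diketonate 11, the thermodynamic sink, which is too weak a nucleophile to react again. The substrate secures chemoselectivity because 3 has a single enolisable position (its methyl group) and, with every phenol benzylated, offers no phenoxide that could trap the aroylpalladium as an aryl ester or quench the enolate.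

Step 6
Reactants: 12 1-[4-(benzyloxy)-2,3,5-trimethoxyphenyl]-3-[2,4,6-tris(benzyloxy)phenyl]propane-1,3-dione
Product: 13 1-(4-hydroxy-2,3,5-trimethoxyphenyl)-3-(2,4,6-trihydroxyphenyl)propane-1,3-dione
Conditions: H2 (1 atm), 10% Pd/C, EtOAc/MeOH, rt
Reagents that add atoms: none
Why: Catalytic hydrogenolysis cleaves all four aryl benzyl ethers under neutral conditions that leave methyl ethers untouched and reduce the enolised, electron-rich diaryl diketone far more slowly than O–benzyl bonds are cut, which is the known way from benzyl-protected dibenzoylmethanes to their 2'-hydroxy forms.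

Step 7
Reactants: 13 1-(4-hydroxy-2,3,5-trimethoxyphenyl)-3-(2,4,6-trihydroxyphenyl)propane-1,3-dione
Product: 14 5,7-dihydroxy-2-(4-hydroxy-2,3,5-trimethoxyphenyl)-4H-chromen-4-one (5,7,4'-trihydroxy-2',3',5'-trimethoxyflavone)
Conditions: H2SO4 (cat.), AcOH, 95 °C, N2
Reagents that add atoms: none
Why: Acid-catalysed cyclodehydration of a 2'-hydroxydibenzoylmethane (the closing step of the Baker–Venkataraman flavone synthesis) lets one of the two equivalent ortho hydroxyls of ring A add to the C2 carbonyl, loss of water from the hemiketal forms O1–C2 and C2=C3 of ring C, and the other ortho hydroxyl becomes the chelated 5-OH while the aryl methyl ethers survive catalytic acid.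

Compound list
1 | 1-(2,4,6-trihydroxyphenyl)ethanone | CC(=O)c1c(O)cc(O)cc1O | starting material
2 | benzyl bromide | BrCc1ccccc1 | starting material
3 | 1-[2,4,6-tris(benzyloxy)phenyl]ethanone | CC(=O)c1c(OCc2ccccc2)cc(OCc2ccccc2)cc1OCc1ccccc1 | intermediate
4 | 1,2,3,4-tetramethoxybenzene | COc1ccc(OC)c(OC)c1OC | starting material
5 | dichloro(2,3,6-trimethoxyphenoxy)borane | COc1ccc(OC)c(OB(Cl)Cl)c1OC | intermediate
6 | 2,3,6-trimethoxyphenol | COc1ccc(OC)c(O)c1OC | intermediate
7 | 4-bromo-2,3,6-trimethoxyphenol | COc1cc(Br)c(OC)c(OC)c1O | intermediate
8 | 2-(benzyloxy)-5-bromo-1,3,4-trimethoxybenzene | COc1cc(Br)c(OC)c(OC)c1OCc1ccccc1 | intermediate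
9 | carbon monoxide | [C-]#[O+] | starting material
10 | sodium 1-[2,4,6-tris(benzyloxy)phenyl]ethen-1-olate | [Na+].C=C([O-])c1c(OCc2ccccc2)cc(OCc2ccccc2)cc1OCc1ccccc1 | intermediate
11 | sodium salt of diketone 12 (deprotonated at C3) | [Na+].COc1cc(C(=O)[CH-]C(=O)c2c(OCc3ccccc3)cc(OCc3ccccc3)cc2OCc2ccccc2)c(OC)c(OC)c1OCc1ccccc1 | intermediate
12 | 1-[4-(benzyloxy)-2,3,5-trimethoxyphenyl]-3-[2,4,6-tris(benzyloxy)phenyl]propane-1,3-dione | COc1cc(C(=O)CC(=O)c2c(OCc3ccccc3)cc(OCc3ccccc3)cc2OCc2ccccc2)c(OC)c(OC)c1OCc1ccccc1 | intermediate
13 | 1-(4-hydroxy-2,3,5-trimethoxyphenyl)-3-(2,4,6-trihydroxyphenyl)propane-1,3-dione | COc1cc(C(=O)CC(=O)c2c(O)cc(O)cc2O)c(OC)c(OC)c1O | intermediate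
14 | 5,7-dihydroxy-2-(4-hydroxy-2,3,5-trimethoxyphenyl)-4H-chromen-4-one | COc1cc(-c2cc(=O)c3c(O)cc(O)cc3o2)c(OC)c(OC)c1O | target

Total step count: 7
Longest linear sequence: 6 steps (4 to 14 through steps 2, 3, 4, 5, 6 and 7); step 1 is the side branch.

Steps most likely to fail

1. Step 5.
- What may go wrong: oxidative addition to the electron-rich, ortho-substituted bromide may be too slow under CO. The catalyst could then decay to palladium black, and hydrodebromination or non-carbonylative arylation could take over.
- Fallback: no palladium is used, the two bonds at C2 are made one after the other, and C2 comes from CO2. It sets out from 8 (with 3 as partner) and comes back at 12.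
- Bromine–lithium exchange on 8 (n-BuLi, THF, −78 °C) gives [4-(benzyloxy)-2,3,5-trimethoxyphenyl]lithium F1. CO2 and an acidic work-up give 4-(benzyloxy)-2,3,5-trimethoxybenzoic acid F2. (COCl)2 with catalytic DMF in CH2Cl2 gives 4-(benzyloxy)-2,3,5-trimethoxybenzoyl chloride F3.
- F3 is added at −78 °C to two equivalents of enolate 10, made from 3 as in step 5. This Claisen-type C-acylation leads through 11 to 12 after the acid quench.

2. Step 2.
- What may go wrong: cleavage may not stop after one methyl group, because the boron aryloxide can assist a second demethylation at the neighbouring methoxy group by chelation. It may also stray to an outer methoxy group.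
- Fallback: the oxygen is put in rather than a methyl group taken off. It leaves 4 aside, sets out from commercial 1,2,4-trimethoxybenzene F4 and comes back at 6.
- n-BuLi (THF, 0 °C) deprotonates C3, the position between two methoxy groups (directed ortho metalation), to give (2,3,6-trimethoxyphenyl)lithium F5. B(OMe)3 at −78 °C converts it into dimethyl (2,3,6-trimethoxyphenyl)boronate F6. H2O2 in AcOH then oxidises the C–B bond at the same carbon to give 6.

3. Step 6.
- What may go wrong: reduction of the enolised diketone or of its benzylic carbonyl may compete while the doubly flanked 4'-O-benzyl ether is still being cleaved. The open polyphenol may also oxidise in air on handling.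
- Fallback: ring C is closed before the hydrogenolysis. It sets out from 12 and comes back at 14.
- MgBr2·OEt2 (toluene/Et2O, reflux) binds between the C4 carbonyl oxygen and one of the two equivalent ortho benzyloxy groups, and bromide removes that benzyl group alone. This gives 1-[2,4-bis(benzyloxy)-6-hydroxyphenyl]-3-[4-(benzyloxy)-2,3,5-trimethoxyphenyl]propane-1,3-dione F7.
- TsOH·H2O in toluene at reflux with removal of water closes ring C to 5,7-bis(benzyloxy)-2-[4-(benzyloxy)-2,3,5-trimethoxyphenyl]-4H-chromen-4-one F8. Hydrogenolysis of this robust flavone (H2, 10% Pd/C, THF/MeOH) gives 14 directly.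

Further compounds
F1 | step 5 | [4-(benzyloxy)-2,3,5-trimethoxyphenyl]lithium | [Li]c1cc(OC)c(OCc2ccccc2)c(OC)c1OC
F2 | step 5 | 4-(benzyloxy)-2,3,5-trimethoxybenzoic acid | COc1cc(C(=O)O)c(OC)c(OC)c1OCc1ccccc1
F3 | step 5 | 4-(benzyloxy)-2,3,5-trimethoxybenzoyl chloride | COc1cc(C(=O)Cl)c(OC)c(OC)c1OCc1ccccc1
F4 | step 2 | 1,2,4-trimethoxybenzene (bought) | COc1ccc(OC)c(OC)c1
F5 | step 2 | (2,3,6-trimethoxyphenyl)lithium | COc1ccc(OC)c(OC)c1[Li]
F6 | step 2 | dimethyl (2,3,6-trimethoxyphenyl)boronate | COc1ccc(OC)c(OC)c1B(OC)OC
F7 | step 6 | 1-[2,4-bis(benzyloxy)-6-hydroxyphenyl]-3-[4-(benzyloxy)-2,3,5-trimethoxyphenyl]propane-1,3-dione | COc1cc(C(=O)CC(=O)c2c(O)cc(OCc3ccccc3)cc2OCc2ccccc2)c(OC)c(OC)c1OCc1ccccc1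
F8 | step 6 | 5,7-bis(benzyloxy)-2-[4-(benzyloxy)-2,3,5-trimethoxyphenyl]-4H-chromen-4-one | COc1cc(-c2cc(=O)c3c(OCc4ccccc4)cc(OCc4ccccc4)cc3o2)c(OC)c(OC)c1OCc1ccccc1
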